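**Retrosynthetic overview**

1. The lactone ring is closed last by forming the C14–C15 bond: a zerovalent-palladium C(sp3)–H alkylation joins the chloromethyl ester carbon C15 of 16 to the C14 methyl group. The enabling feature is the fully substituted C13, shared by both five-membered rings, which carries the carboxyl C16 and the methyl C14 side by side, so Pd–C15 has no β-hydrogen and reaches C14–H through the six-membered cycle Pd–C15–O–C16–C13–C14.
2. The tetrahydrofuran ring comes before that: the C9–O bond forms when the C13 hydroxyl captures the tertiary C9 cation. C13, with its oxygen, methyl and carboxyl, comes from (R)-lactic acid by alkylation of its dioxolanone enolate with allylic bromide 8 (C12–C13 bond); C11–C12 is a vinyl group added to the C9 ketone.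
3. The cis-decalin comes first: rings A and B are made together by an enantioselective Diels–Alder reaction of 2,6-dimethylbenzoquinone with 4-methylpenta-1,3-diene (bonds C1–C10 and C4–C5). C6 and C8 are then set by convex-face reduction, hydroxyl-directed hydrogenation and Mitsunobu inversion.
4. Ring order: rings A and B (step 1), tetrahydrofuran (step 9), lactone (step 11).

Key step: step 11

Remark (reading of the target): the SMILES is taken literally as (5S,6S,8R,9R,10R,13R), a cis-fused decalin in which H-5, the 6-acetoxy group, the C8 methyl, the C9 oxygen and the C10 methyl lie on one face (called α; ring A lies on the β face).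
Remark (numbering): labdane numbers are used: C1–C3 are the ring A CH2 groups, C4 is CMe2, C5 the ring-fusion CH, C6 the CH–O, C7 the CH2, C8 the CH–CH3, C9 the spiro C–O, C10 the ring-fusion C–CH3, C11/C12 the tetrahydrofuran CH2CH2, C13 the carbon shared by tetrahydrofuran and lactone, C14/C15 the lactone CH2CH2 (C15 on oxygen), C16 the lactone carbonyl.
Remark (assumption): the antipode of the step 1 catalyst that delivers the (5S,10R) adduct is used; the sense of induction is assigned by analogy and would be corrected by switching to the mirror-image catalyst.

**Route**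

Step 1
Reactants: 1 (2,6-dimethyl-1,4-benzoquinone); 2 (4-methylpenta-1,3-diene)
Product: 3 cis-fused enedione adduct
Conditions: (S)-o-tolyl-oxazaborolidine from α,α-diphenylprolinol activated with HNTf2 (20 mol %), CH2Cl2, −78 to −40 °C
Reagents that add atoms: none
Why: This is a catalytic enantioselective Diels–Alder reaction in which suprafacial addition to the methyl-bearing quinone double bond sets C5 and C10 cis in one event, the bulky CMe2 terminus of the diene bonds to the unsubstituted quinone carbon, and the catalyst bound to the less hindered carbonyl shields one face to give the (5S,10R) adduct.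

Step 2
Reactants: 3 (cis-fused enedione adduct)
Product: 4 6β-hydroxy enone
Conditions: NaBH4, CeCl3·7H2O, MeOH, −78 °C
Reagents that add atoms: none
Why: In this Luche 1,2-reduction the C6 carbonyl, the one not flanked by a quaternary carbon, should react selectively and hydride should enter from the convex α face away from ring A, which places the new hydroxyl β (6R).

Step 3
Reactants: 4 (6β-hydroxy enone)
Product: 5 saturated 6β-hydroxy ketone
Conditions: H2 (1 atm), [Ir(cod)(PCy3)(py)]PF6 (5 mol %), CH2Cl2, rt
Reagents that add atoms: none
Why: In this hydroxyl-directed homogeneous hydrogenation the cationic iridium catalyst binds the 6β-hydroxyl and should deliver H2 to C7=C8 from the β face, so the C8 methyl ends α (8R), while the unhindered ring A alkene is saturated in the same operation.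

Step 4
Reactants: 5 (saturated 6β-hydroxy ketone)
Product: 6 vinyl carbinol diol
Conditions: CH2=CHMgBr (3 equiv), CeCl3 (3 equiv), THF, −78 to 0 °C
Reagents that add atoms: vinylmagnesium bromide C=C[Mg]Br
Why: The non-basic organocerium reagent should add 1,2 to the hindered, enolisable C9 ketone without epimerising C8 (one equivalent is spent on the hydroxyl); attack from the open α face is expected, but the C9 configuration is erased in step 9.

Step 5
Reactants: 6 (vinyl carbinol diol)
Product: 7 6α-acetate
Conditions: AcOH, PPh3, DIAD, toluene, 0 °C to rt
Reagents that add atoms: acetic acid CC(=O)O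
Why: In this Mitsunobu reaction acetate should displace the activated axial 6β-hydroxyl by SN2 attack from the open α face, inverting C6 to the required 6α-acetate (6S), while the tertiary allylic alcohol does not react.

Step 6
Reactants: 7 (6α-acetate)
Product: 8 allylic bromide
Conditions: PBr3 (0.4 equiv), pyridine (cat.), Et2O, −10 °C
Reagents that add atoms: phosphorus tribromide BrP(Br)Br
Why: Bromination of the tertiary vinyl carbinol with allylic transposition (SN2′) should give the primary allylic bromide with the C9=C11 double bond, whose geometry does not matter because C9 becomes a cation in step 9.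

Step 7
Reactants: 9 ((R)-lactic acid); 10 (pivalaldehyde)
Product: 11 cis-dioxolanone
Conditions: TsOH·H2O (cat.), H2SO4 (cat.), pentane, reflux with water separator, recrystallise
Reagents that add atoms: none
Why: Acid-catalysed acetalisation (first stage of self-regeneration of stereocentres) should give mainly the cis-dioxolanone, which stores the configuration of lactic acid in the new acetal centre (2R).

Step 8
Reactants: 8 (allylic bromide); 11 (cis-dioxolanone)
Product: 13 alkylated dioxolanone, via lithium enolate 12 (not isolated)
Conditions: LiN(iPr)2, THF, −78 °C; then 8, −78 to −30 °C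
Reagents that add atoms: none
Why: In this diastereoselective enolate alkylation (self-regeneration of stereocentres) the planar lithium enolate should be alkylated by the allylic bromide in SN2 fashion on the face anti to the tert-butyl group, which creates the quaternary C13 in the configuration that becomes 13R in the target.

Step 9
Reactants: 13 (alkylated dioxolanone)
Product: 15 spiro-tetrahydrofuran acid, via hydroxy acid 14 (not isolated)
Conditions: CF3CO2H/H2O 9:1, rt; evaporate; CF3SO3H (10 mol %), CH2Cl2, 0 °C
Reagents that add atoms: none
Why: Acylal hydrolysis followed by acid-mediated Markovnikov hydroalkoxylation should work because protonation of C11 gives the tertiary C9 cation common to both alkene isomers, which the C13 hydroxyl captures axially on the α face (the β face is blocked by the axial C1 of ring A while the 6-acetate and 8-methyl stay equatorial), setting C9 (R) and closing the tetrahydrofuran.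

Step 10
Reactants: 15 (spiro-tetrahydrofuran acid)
Product: 16 chloromethyl ester
Conditions: ClCH2OSO2Cl, NaHCO3, Bu4NHSO4 (cat.), CH2Cl2/H2O, rt
Reagents that add atoms: chloromethyl chlorosulfate ClCOS(Cl)(=O)=O
Why: Phase-transfer O-alkylation of the carboxylate (SN2 at the sulfate-bearing carbon) should give the chloromethyl ester without touching the acetate or the ether.

Step 11
Reactants: 16 (chloromethyl ester)
Product: 17 target spirolactone
Conditions: Pd2(dba)3 (5 mol %), PCy3·HBF4 (20 mol %), 1-AdCO2H (30 mol %), Cs2CO3, mesitylene, 4 Å MS, 110 °C
Reagents that add atoms: none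
Why: Proposed new method: oxidative addition of zerovalent palladium into the activated C15–Cl bond should give an (acyloxy)methyl–Pd chloride that has no β-hydrogen, carboxylate-assisted concerted metalation–deprotonation of the C14 methyl C–H then gives the six-membered palladacycle Pd–C15–O–C16–C13–C14, and C(sp3)–C(sp3) reductive elimination forms C14–C15. The closest known reaction type is the zerovalent-palladium-catalysed intramolecular C(sp3)–H alkylation of α-chloroamides to β-lactams, together with the C(sp3)–H arylation of methyl groups on quaternary carbons that closes five-membered rings through six-membered palladacycles. The γ-lactone ring is closed by reductive elimination from that palladacycle, formally a 5-exo-tet closure in which C14 replaces chloride at C15. No stereocentre is created; C13 keeps the configuration set in step 8 because none of its bonds is broken, and the base is too weak to touch the other centres. The step needs site selectivity for the primary C14–H over the ring methylene C12–H, and oxidative addition must outrun displacement of chloride by carboxylate; the first is secured by the strong primary-over-secondary preference of concerted metalation–deprotonation at a methyl on the quaternary C13, the second by insoluble Cs2CO3 with only a catalytic, hindered carboxylic acid as proton shuttle in a dry non-polar solvent.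

**Compound list**

1 | 2,6-dimethyl-1,4-benzoquinone | CC1=CC(=O)C=C(C)C1=O | starting material
2 | 4-methylpenta-1,3-diene | C=CC=C(C)C | starting material
3 | (4aS,8aR)-2,5,5,8a-tetramethyl-4a,5,8,8a-tetrahydronaphthalene-1,4-dione (cis-fused; labdane numbering 5S,10R) | O=C1C=C(C)C(=O)[C@]2(C)CC=CC(C)(C)[C@H]12 | intermediate
4 | (4R,4aS,8aR)-4-hydroxy-2,5,5,8a-tetramethyl-4a,5,8,8a-tetrahydronaphthalen-1(4H)-one (6β-hydroxy enone) | O[C@@H]1C=C(C)C(=O)[C@]2(C)CC=CC(C)(C)[C@H]12 | intermediate
5 | (2R,4R,4aS,8aR)-4-hydroxy-2,5,5,8a-tetramethyloctahydronaphthalen-1(2H)-one (6β-OH, 8α-CH3, cis-fused) | O[C@@H]1C[C@@H](C)C(=O)[C@]2(C)CCCC(C)(C)[C@H]12 | intermediate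
6 | (1S,2R,4R,4aS,8aR)-1-ethenyl-2,5,5,8a-tetramethyldecahydronaphthalene-1,4-diol (expected C9 epimer drawn: 9β-OH, 9α-vinyl) | O[C@@H]1C[C@@H](C)[C@@](O)(C=C)[C@]2(C)CCCC(C)(C)[C@H]12 | intermediate
7 | 6α-acetate of 6 (labdane numbering 5S,6S,8R,9S,10R): 6-acetoxy-9-hydroxy-9-vinyl-4,4,8,10-tetramethyl-cis-decalin | CC(=O)O[C@H]1C[C@@H](C)[C@@](O)(C=C)[C@]2(C)CCCC(C)(C)[C@H]12 | intermediate
8 | (5S,6S,8R,10R,E)-6-acetoxy-9-(2-bromoethylidene)-4,4,8,10-tetramethyl-cis-decalin | CC(=O)O[C@H]1C[C@@H](C)/C(=C\CBr)[C@]2(C)CCCC(C)(C)[C@H]12 | intermediate
9 | (R)-lactic acid | C[C@@H](O)C(=O)O | starting material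
10 | pivalaldehyde | CC(C)(C)C=O | starting material
11 | (2R,5R)-2-tert-butyl-5-methyl-1,3-dioxolan-4-one | C[C@H]1O[C@@H](C(C)(C)C)OC1=O | intermediate
12 | lithium enolate of 11: lithium (2R)-2-tert-butyl-5-methyl-1,3-dioxol-4-olate | CC1=C(O[Li])O[C@H](C(C)(C)C)O1 | intermediate
13 | (2R,5S)-2-tert-butyl-5-methyl-5-[(E)-2-(6α-acetoxy-4,4,8,10-tetramethyl-cis-decalin-9-ylidene)ethyl]-1,3-dioxolan-4-one | CC(=O)O[C@H]1C[C@@H](C)/C(=C\C[C@]2(C)O[C@@H](C(C)(C)C)OC2=O)[C@]2(C)CCCC(C)(C)[C@H]12 | intermediate
14 | (S)-2-hydroxy-2-methyl-4-(6α-acetoxy-4,4,8,10-tetramethyl-cis-decalin-9-ylidene)butanoic acid (E) | CC(=O)O[C@H]1C[C@@H](C)/C(=C\C[C@](C)(O)C(=O)O)[C@]2(C)CCCC(C)(C)[C@H]12 | intermediate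
15 | (5S,6S,8R,9R,10R,13S)-6-acetoxy-9,13-epoxy-15-norlabdan-16-oic acid (C14 is a methyl on C13) | CC(=O)O[C@H]1C[C@@H](C)[C@]2(CC[C@@](C)(C(=O)O)O2)[C@]2(C)CCCC(C)(C)[C@H]12 | intermediate
16 | chloromethyl ester of 15 | CC(=O)O[C@H]1C[C@@H](C)[C@]2(CC[C@@](C)(C(=O)OCCl)O2)[C@]2(C)CCCC(C)(C)[C@H]12 | intermediate
17 | (5S,6S,8R,9R,10R,13R)-6-acetoxy-9,13-epoxylabdan-16,15-olide | CC(=O)O[C@H]1C[C@@H](C)[C@]2(CC[C@]3(CCOC3=O)O2)[C@]2(C)CCCC(C)(C)[C@H]12 | target

**Step count and risks**

Total step count: 11. Longest linear sequence: 10 steps (steps 1–6 and 8–11; step 7 makes the side-chain building block).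

The three steps most likely to fail:

Step 11 (proposed method). Oxidative addition may be outrun by displacement of the chloride by carboxylate. The palladacycle may also fail to form because the ester must adopt its less favoured s-cis rotamer, or metalation may occur at the ring methylene. The fallback uses known chemistry, sets out from 15 and returns at 17. Divalent-palladium-catalysed β-C(sp3)–H lactonisation of the free acid (Pd(CH3CN)2Cl2, N-acetyl-β-alanine-type ligand, tert-butyl hydroperoxide, CsHCO3, hexafluoroisopropanol, 60 °C) should give the spiro β-lactone F1. Copper-catalysed SN2 opening of F1 at C14 with (isopropoxydimethylsilyl)methylmagnesium chloride (CuBr·SMe2 cat., THF, −30 °C) should give the silyl acid F2, with C14–C15 formed intermolecularly. Tamao oxidation of F2 (H2O2, KF, KHCO3, THF/MeOH) and spontaneous lactonisation of the resulting hydroxy acid should give 17.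

Step 1. The cis-substituted diene terminus reacts sluggishly, so diene oligomerisation under the cationic catalyst or an uncatalysed background reaction may erode conversion and enantioselectivity. The fallback sets out from 1 and 2 and returns at 4. An uncatalysed cycloaddition (toluene, 80 °C, sealed tube, or 12 kbar at rt) should give the racemic adduct, that is 3 together with its enantiomer F3. An enantiomer-selective oxazaborolidine-catalysed borane reduction ((S)-2-methyl-oxazaborolidine from α,α-diphenylprolinol, catecholborane, toluene, −78 °C) then replaces step 2. It should reduce only the enantiomer whose convex face matches the catalyst, giving 4 and leaving F3 behind for separation.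

Step 5. SN2 inversion at the hindered C6 carbinol may lose to elimination. The fallback sets out from 6 and returns at 7. Meerwein–Ponndorf–Verley/Oppenauer equilibration (Al(OiPr)3, isopropanol, acetone (cat.), toluene, 80 °C) should convert the axial 6β-alcohol through the transient C6 ketone into the thermodynamically preferred equatorial 6α-alcohol F4. Selective acetylation of its secondary hydroxyl (Ac2O, pyridine, DMAP (cat.), CH2Cl2, 0 °C) should give 7.

**Further compounds**

F1 | step 11 | spiro β-lactone: (5S,6S,8R,9R,10R,13R)-6-acetoxy-9,13-epoxy-15-norlabdan-16,14-olide | CC(=O)O[C@H]1C[C@@H](C)[C@]2(CC[C@]3(COC3=O)O2)[C@]2(C)CCCC(C)(C)[C@H]12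
F2 | step 11 | silyl acid: 6α-acetoxy-9,13-epoxy-15-(isopropoxydimethylsilyl)labdan-16-oic acid | CC(=O)O[C@H]1C[C@@H](C)[C@]2(CC[C@@](CC[Si](C)(C)OC(C)C)(C(=O)O)O2)[C@]2(C)CCCC(C)(C)[C@H]12
F3 | step 1 | enantiomer of 3: (4aR,8aS)-2,5,5,8a-tetramethyl-4a,5,8,8a-tetrahydronaphthalene-1,4-dione | O=C1C=C(C)C(=O)[C@@]2(C)CC=CC(C)(C)[C@@H]12
F4 | step 5 | 6α-alcohol: C6 epimer of diol 6 | O[C@H]1C[C@@H](C)[C@@](O)(C=C)[C@]2(C)CCCC(C)(C)[C@H]12
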